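The readings come from a simulation on assumed constants; scatter was added.

**The trap.** The easy mistake with amber was to carry over ochre's yield, 42.0 % of its starting material at the last reading, though amber's charges are lopsided.

| flask | starting material | coupling partner | target | time |
|---|---|---|---|---|
| ochre | 0.600 M | 0.720 M |  |  |
| violet | 0.600 M | 0.720 M | 0.300 M |  |
| amber | 1.80 M | 0.240 M |  | 140 min |

| ochre run: time / min | ochre run: [target] / M | violet run: time / min | violet run: [target] / M |
|---|---|---|---|
| 5.0 | 0.004 | 5.0 | 0.422 |
| 15 | 0.028 | 15 | 0.582 |
| 29 | 0.098 | 29 | 0.640 |
| 46 | 0.181 | 46 | 0.668 |
| 66 | 0.209 | 66 | 0.668 |
| 88 | 0.235 | 88 | 0.698 |
| 110 | 0.239 | 110 | 0.698 |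
| 140 | 0.252 | 140 | 0.706 |

(scatter of a reading: 0.009 M)

1. target in the amber run at 140 min, as a share of the starting material charged
2. which of these the readings show (the product binds the second partner / the product binds the substrate / the product speeds the reaction)

- Overall: starting material + coupling partner -> target.
- Constant volume, constant temperature.
- "The second partner" is coupling partner.

**The seed.** At 5.0 min, violet, charged like ochre but seeded with target, had made 20.3 % of its starting material, far more than ochre's 0.667 %. Target that bound either reactant should have held violet back, so I read the target as speeding the reaction.

**First way.** In amber the coupling partner is the limiting reagent. Its charge is 13.3 % of the starting material, and that share is amber's ceiling.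

**Second way.** The two charges multiply to the same figure in amber as in ochre. I therefore assumed a rate of one common time factor multiplied by the two concentrations, which also assumes that target builds alike in both flasks. Undoing the fall of both reactants in ochre up to its last reading gave 22.8 % of amber's charge. I call this the drive, the amount made by then had both charges held at their start values.

**Where they part.** The drive stands higher than the ceiling, and the drive is the one that cheats, since it keeps amber's partner at its full charge. Holding amber's starting material at its charge and letting the rate fall with the partner left, I reckoned the share made as the ceiling times one minus the exponential of minus drive over ceiling. I committed to 10.9 %.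

The forecast stood at 9.7 %, reading in ochre “a lag, then a burst, so the product speeds the reaction”.

**The result.** Amber gave 11.1 %, and the readings show that the product speeds the reaction: where equal amounts had been made, violet's rate was ten times ochre's.

    starting material → intermediate (0.04566 min⁻¹)
    intermediate + coupling partner → target (0.01710 M⁻¹ min⁻¹)
    intermediate → side product (0.01872 min⁻¹)
    starting material + coupling partner + target → 2 target (0.2286 M⁻² min⁻¹)

Put back through the same partner brake, amber's 11.1 % asks for a drive of 23.6 % of its charge, against 22.8 % taken from ochre. Reckoned on each flask's own charge, ochre's drive was 68.4 %, and violet's, from the target made beyond its seed, was 180 %.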